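**Plan**

- Retrosynthesis: the two O–Si bonds and the C6–C7 saturation are removed first; C5–C10 and C8–C9 are then cut together (retro intramolecular Diels–Alder) to an open-chain (E,E)-dienyl chloroallene. C11–Cl goes back to a tertiary propargylic alcohol (SNi′), aryl–C11 to a Sonogashira coupling, and the chain to two Suzuki couplings.
- Enabling feature: in ring B the exocyclic, fully substituted C9=C11(Cl)Ar alkene sits next to the quaternary ring-fusion carbon C10. It is the π-bond that an allene C10=C9=C11 leaves behind when its other π-bond (C9=C10) acts as dienophile. Ring B is then the cycloadduct ring and ring A the ring closed by the four-carbon tether C1–C4.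
- Forward: the dienyl chain is built linearly, the C10 carbinol centre is set by Sharpless epoxidation and unmasked as a tertiary alkynol, the arene is attached, the alcohol is turned into the chloroallene, and one thermal cycloaddition closes ring A and ring B together; diimide and fluoride finish.
- Stereochemistry: Sharpless epoxidation (D-(−)-diethyl tartrate) → tertiary C–O centre → allene axis (syn 1,3-transfer) → C10, C5, C8 and the (E)-chloroalkene geometry in the cycloaddition.

Key step: step 13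

Remark: locants C1–C11 are those of the target skeleton (C4 = CMe2, C5 and C10 = ring fusion, C8 = CHMe, C9=C11 = exocyclic alkene); the SMILES of allene 20 gives the axis by the extended tetrahedral convention.

**Step 1**
Reactants: 1 2,2-dimethylpent-4-enal
Product: 2 (1E)-1-iodo-3,3-dimethylhexa-1,5-diene
Conditions: CrCl2, CHI3, THF, 0 °C to rt
Reagents that add atoms: iodoform, IC(I)I
Why: Takai olefination; the geminal dichromium species adds to the aldehyde and eliminates to the (E)-vinyl iodide, a branched α-carbon favouring E, and the terminal alkene is inert.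

**Step 2**
Reactants: 2 (1E)-1-iodo-3,3-dimethylhexa-1,5-diene; 3 (E)-prop-1-en-1-ylboronic acid
Product: 4 (5E,7E)-4,4-dimethylnona-1,5,7-triene
Conditions: Pd(PPh3)4 (cat.), aq. KOH, THF, rt
Reagents that add atoms: none
Why: Suzuki–Miyaura coupling of an alkenyl iodide with an alkenylboronic acid goes with retention at both partners, so the (E,E)-diene should be formed stereodefined.

**Step 3**
Reactants: 5 ethyl acetoacetate
Product: 6 ethyl (2E)-3-{[(trifluoromethyl)sulfonyl]oxy}but-2-enoate
Conditions: Tf2O, aq. Me4NOH, hexanes, 5 °C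
Reagents that add atoms: trifluoromethanesulfonic anhydride, O=S(=O)(OS(=O)(=O)C(F)(F)F)C(F)(F)F
Why: O-triflation of the β-keto ester enolate with a non-chelating ammonium counter-ion is the known (E)-selective variant, a chelating lithium base giving the (Z) isomer instead.

**Step 4**
Reactants: 4 (5E,7E)-4,4-dimethylnona-1,5,7-triene; 6 ethyl (2E)-3-{[(trifluoromethyl)sulfonyl]oxy}but-2-enoate
Product: 8 ethyl (2E,8E,10E)-3,7,7-trimethyldodeca-2,8,10-trienoate, via B-alkyl-9-BBN 7 (not isolated)
Conditions: 9-BBN, THF, 0 °C to rt; then 6, Pd(dppf)Cl2 (cat.), aq. K3PO4, DMF, rt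
Reagents that add atoms: 9-borabicyclo[3.3.1]nonane, B1C2CCCC1CCC2 (its atoms stay only in intermediate 7)
Why: 9-BBN hydroborates only the monosubstituted terminal alkene (anti-Markovnikov) and the B-alkyl Suzuki–Miyaura coupling with the β-triflyloxy enoate proceeds with retention, giving the (E)-trisubstituted enoate.

**Step 5**
Reactants: 8 ethyl (2E,8E,10E)-3,7,7-trimethyldodeca-2,8,10-trienoate
Product: 9 (2E,8E,10E)-3,7,7-trimethyldodeca-2,8,10-trien-1-ol
Conditions: i-Bu2AlH (2.2 equiv), CH2Cl2, −78 °C; aq. potassium sodium tartrate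
Reagents that add atoms: none
Why: 1,2-reduction of an α,β-unsaturated ester by i-Bu2AlH gives the allylic alcohol without touching the alkenes.

**Step 6**
Reactants: 9 (2E,8E,10E)-3,7,7-trimethyldodeca-2,8,10-trien-1-ol
Product: 10 [(2R,3R)-3-methyl-3-[(5E,7E)-4,4-dimethylnona-5,7-dien-1-yl]oxiran-2-yl]methanol
Conditions: Ti(OiPr)4 (cat.), D-(−)-diethyl tartrate (cat.), t-BuOOH, 4 Å MS, CH2Cl2, −20 °C
Reagents that add atoms: tert-butyl hydroperoxide, CC(C)(C)OO
Why: Sharpless asymmetric epoxidation; the titanium tartrate binds the allylic hydroxyl and epoxidises only that alkene, and D-(−)-tartrate should give the (2R,3R)-epoxide from an (E)-3-methylalk-2-en-1-ol (mirror image of the geraniol/L-(+)-tartrate outcome), which fixes the C–O centre that becomes C10.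

**Step 7**
Reactants: 10 [(2R,3R)-3-methyl-3-[(5E,7E)-4,4-dimethylnona-5,7-dien-1-yl]oxiran-2-yl]methanol
Product: 11 (2S,3R)-2-(chloromethyl)-3-methyl-3-[(5E,7E)-4,4-dimethylnona-5,7-dien-1-yl]oxirane
Conditions: PPh3, CCl4, NaHCO3, reflux
Reagents that add atoms: carbon tetrachloride, ClC(Cl)(Cl)Cl
Why: Appel reaction of the primary alcohol under neutral conditions leaves the epoxide and its two stereocentres untouched (the descriptor at C2 changes only because CH2Cl outranks C3).

**Step 8**
Reactants: 11 (2S,3R)-2-(chloromethyl)-3-methyl-3-[(5E,7E)-4,4-dimethylnona-5,7-dien-1-yl]oxirane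
Product: 13 (3R,8E,10E)-3,7,7-trimethyldodeca-8,10-dien-1-yn-3-ol, via chlorovinyl carbinol alkoxide 12 (not isolated)
Conditions: LiN(i-Pr)2 (3.5 equiv), THF, −78 to −30 °C; aq. NH4Cl
Reagents that add atoms: none
Why: base-induced double elimination of a 2,3-epoxy chloride (deprotonation at CH2Cl opens the epoxide, then dehydrochlorination gives the alkyne); the tertiary C–O bond is not touched, so its configuration is kept.

**Step 9**
Reactants: 14 4-hydroxy-3-iodo-5-methoxybenzaldehyde (5-iodovanillin)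
Product: 16 2-iodo-6-methoxybenzene-1,4-diol, via aryl formate 15 (not isolated)
Conditions: 30% H2O2, aq. NaOH, THF, 0 °C to rt, N2; then aq. HCl
Reagents that add atoms: hydrogen peroxide, OO
Why: Dakin oxidation of a para-hydroxybenzaldehyde (aryl migration in the peroxide adduct, then hydrolysis of the formate) gives the hydroquinone with the iodine where the side chain is needed.

**Step 10**
Reactants: 16 2-iodo-6-methoxybenzene-1,4-diol
Product: 17 1,4-bis(tert-butyldimethylsilyloxy)-2-iodo-6-methoxybenzene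
Conditions: TBSCl, imidazole, DMF, rt
Reagents that add atoms: tert-butyldimethylsilyl chloride, CC(C)(C)[Si](C)(C)Cl
Why: standard silylation of both phenols; aryl silyl ethers survive amine bases, SOCl2/pyridine, heat and diimide and are removed by fluoride at the end.

**Step 11**
Reactants: 13 (3R,8E,10E)-3,7,7-trimethyldodeca-8,10-dien-1-yn-3-ol; 17 1,4-bis(tert-butyldimethylsilyloxy)-2-iodo-6-methoxybenzene
Product: 18 (3R,8E,10E)-1-[2,5-bis(tert-butyldimethylsilyloxy)-3-methoxyphenyl]-3,7,7-trimethyldodeca-8,10-dien-1-yn-3-ol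
Conditions: Pd(PPh3)2Cl2 (cat.), CuI (cat.), Et3N, THF, rt
Reagents that add atoms: none
Why: Sonogashira coupling of a terminal alkyne with an aryl iodide tolerates the free tertiary alcohol and the diene and does not touch the stereocentre.

**Step 12**
Reactants: 18 (3R,8E,10E)-1-[2,5-bis(tert-butyldimethylsilyloxy)-3-methoxyphenyl]-3,7,7-trimethyldodeca-8,10-dien-1-yn-3-ol
Product: 20 1,4-bis(tert-butyldimethylsilyloxy)-2-[(aR,8E,10E)-1-chloro-3,7,7-trimethyldodeca-1,2,8,10-tetraen-1-yl]-6-methoxybenzene, via propargylic chlorosulfite 19 (not isolated)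
Conditions: SOCl2, pyridine, Et2O, −40 to 0 °C; used at once
Reagents that add atoms: thionyl chloride, O=S(Cl)Cl
Why: SNi′ collapse of the propargylic chlorosulfite delivers chloride to the alkyne terminus C11 on the face from which oxygen leaves (syn 1,3-substitution), so the (R) carbinol centre should be converted into the (aR) allene axis, with ether and low temperature limiting ion-pair scrambling.

**Step 13**
Reactants: 20 1,4-bis(tert-butyldimethylsilyloxy)-2-[(aR,8E,10E)-1-chloro-3,7,7-trimethyldodeca-1,2,8,10-tetraen-1-yl]-6-methoxybenzene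
Product: 21 1,4-bis(tert-butyldimethylsilyloxy)-2-{(E)-chloro[(2S,4aS,8aS)-2,5,5,8a-tetramethyl-4a,5,6,7,8,8a-hexahydronaphthalen-1(2H)-ylidene]methyl}-6-methoxybenzene
Conditions: PhMe (0.005 M, degassed), BHT, propylene oxide, 150 °C, sealed tube
Reagents that add atoms: none
Why: Proposed new method: a thermal [4+2] (concerted or strongly asynchronous) in which the C9=C10 π-bond of the chloroallene is the 2π partner and the (E,E)-diene C5–C8 the 4π partner forms C5–C10 and C8–C9 and leaves the orthogonal C9=C11 π-bond as the exocyclic chloro(aryl)alkene; the closest known reaction type is the intramolecular Diels–Alder reaction of 1,3,9-decatrienes with allenic dienophiles, including axis-to-centre chirality transfer, but a 1-chloro-1-arylallene has not been used in this way. Ring B is closed by the cycloaddition itself (cyclohexene) and ring A as the fused six-membered ring through the tether C1–C4 (type 1 closure; only the C9=C10 bond reaches the diene through a six-membered tether, which excludes the C9=C11 bond). C10 is set by the allene axis: Cl and aryl on C11 lie on the two faces of the C9=C10 bond, the diene adds to the face that carries the small Cl and away from the ortho-silyloxy aryl group, and the same choice puts C8 cis to Cl and the aryl cis to C10, i.e. the (E)-chloroalkene. C5 follows from the chair-like tether with the C10 methyl endo and the tether exo (trans ring fusion), and C8 from suprafacial addition to the (E,E)-diene, which places the C8 methyl cis to the C10 methyl. The step needs face selectivity, trans over cis fusion and a cycloaddition that outruns ionisation, HCl loss or dimerisation of the allene: the first is secured by the size difference between Cl and aryl, the second is expected (the cis transition state folds C1–C2 under the diene) but not assured, and high dilution, a non-polar solvent, BHT and an acid scavenger serve the third.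

**Step 14**
Reactants: 21 1,4-bis(tert-butyldimethylsilyloxy)-2-{(E)-chloro[(2S,4aS,8aS)-2,5,5,8a-tetramethyl-4a,5,6,7,8,8a-hexahydronaphthalen-1(2H)-ylidene]methyl}-6-methoxybenzene
Product: 22 1,4-bis(tert-butyldimethylsilyloxy)-2-{(E)-chloro[(2S,4aS,8aS)-2,5,5,8a-tetramethyloctahydronaphthalen-1(2H)-ylidene]methyl}-6-methoxybenzene
Conditions: 2-nitrobenzenesulfonyl hydrazide, Et3N, CH2Cl2, rt
Reagents that add atoms: none
Why: diimide reduction; concerted syn transfer of H2 is much faster to the cis-disubstituted C6=C7 bond than to the tetrasubstituted aryl chloroalkene and does not cleave C–Cl, and no stereocentre is created.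

**Step 15**
Reactants: 22 1,4-bis(tert-butyldimethylsilyloxy)-2-{(E)-chloro[(2S,4aS,8aS)-2,5,5,8a-tetramethyloctahydronaphthalen-1(2H)-ylidene]methyl}-6-methoxybenzene
Product: 23 2-{(E)-chloro[(2S,4aS,8aS)-2,5,5,8a-tetramethyloctahydronaphthalen-1(2H)-ylidene]methyl}-6-methoxybenzene-1,4-diol
Conditions: Bu4NF, AcOH, THF, 0 °C, argon
Reagents that add atoms: none
Why: fluoride cleaves both aryl silyl ethers, and acetic acid keeps the phenols protonated so the electron-rich hydroquinone is not exposed as a phenoxide to oxygen.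

**Compound list**

1 | 2,2-dimethylpent-4-enal | C=CCC(C)(C)C=O | starting material
2 | (1E)-1-iodo-3,3-dimethylhexa-1,5-diene | C=CCC(C)(C)/C=C/I | intermediate
3 | (E)-prop-1-en-1-ylboronic acid | C/C=C/B(O)O | starting material
4 | (5E,7E)-4,4-dimethylnona-1,5,7-triene | C=CCC(C)(C)/C=C/C=C/C | intermediate
5 | ethyl acetoacetate | CCOC(=O)CC(C)=O | starting material
6 | ethyl (2E)-3-{[(trifluoromethyl)sulfonyl]oxy}but-2-enoate | CCOC(=O)/C=C(\C)OS(=O)(=O)C(F)(F)F | intermediate
7 | 9-[(5E,7E)-4,4-dimethylnona-5,7-dien-1-yl]-9-borabicyclo[3.3.1]nonane | C/C=C/C=C/C(C)(C)CCCB1C2CCCC1CCC2 | intermediate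
8 | ethyl (2E,8E,10E)-3,7,7-trimethyldodeca-2,8,10-trienoate | CCOC(=O)/C=C(\C)CCCC(C)(C)/C=C/C=C/C | intermediate
9 | (2E,8E,10E)-3,7,7-trimethyldodeca-2,8,10-trien-1-ol | OC/C=C(\C)CCCC(C)(C)/C=C/C=C/C | intermediate
10 | [(2R,3R)-3-methyl-3-[(5E,7E)-4,4-dimethylnona-5,7-dien-1-yl]oxiran-2-yl]methanol | OC[C@H]1O[C@]1(C)CCCC(C)(C)/C=C/C=C/C | intermediate
11 | (2S,3R)-2-(chloromethyl)-3-methyl-3-[(5E,7E)-4,4-dimethylnona-5,7-dien-1-yl]oxirane | ClC[C@H]1O[C@]1(C)CCCC(C)(C)/C=C/C=C/C | intermediate
12 | (3R,8E,10E)-1-chloro-3,7,7-trimethyldodeca-1,8,10-trien-3-ol (lithium alkoxide in the flask, C1=C2 geometry not defined) | C/C=C/C=C/C(C)(C)CCC[C@@](C)(O)C=CCl | intermediate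
13 | (3R,8E,10E)-3,7,7-trimethyldodeca-8,10-dien-1-yn-3-ol | C/C=C/C=C/C(C)(C)CCC[C@@](C)(O)C#C | intermediate
14 | 4-hydroxy-3-iodo-5-methoxybenzaldehyde | COc1cc(C=O)cc(I)c1O | starting material
15 | 4-hydroxy-3-iodo-5-methoxyphenyl formate | COc1cc(OC=O)cc(I)c1O | intermediate
16 | 2-iodo-6-methoxybenzene-1,4-diol | COc1cc(O)cc(I)c1O | intermediate
17 | 1,4-bis(tert-butyldimethylsilyloxy)-2-iodo-6-methoxybenzene | COc1cc(O[Si](C)(C)C(C)(C)C)cc(I)c1O[Si](C)(C)C(C)(C)C | intermediate
18 | (3R,8E,10E)-1-[2,5-bis(tert-butyldimethylsilyloxy)-3-methoxyphenyl]-3,7,7-trimethyldodeca-8,10-dien-1-yn-3-ol | C/C=C/C=C/C(C)(C)CCC[C@@](C)(O)C#Cc1cc(O[Si](C)(C)C(C)(C)C)cc(OC)c1O[Si](C)(C)C(C)(C)C | intermediate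
19 | (3R,8E,10E)-1-[2,5-bis(tert-butyldimethylsilyloxy)-3-methoxyphenyl]-3,7,7-trimethyldodeca-8,10-dien-1-yn-3-yl chlorosulfite | C/C=C/C=C/C(C)(C)CCC[C@@](C)(OS(Cl)=O)C#Cc1cc(O[Si](C)(C)C(C)(C)C)cc(OC)c1O[Si](C)(C)C(C)(C)C | intermediate
20 | 1,4-bis(tert-butyldimethylsilyloxy)-2-[(aR,8E,10E)-1-chloro-3,7,7-trimethyldodeca-1,2,8,10-tetraen-1-yl]-6-methoxybenzene | C/C=C/C=C/C(C)(C)CCCC(C)=[C@@]=C(Cl)c1cc(O[Si](C)(C)C(C)(C)C)cc(OC)c1O[Si](C)(C)C(C)(C)C | intermediate
21 | 1,4-bis(tert-butyldimethylsilyloxy)-2-{(E)-chloro[(2S,4aS,8aS)-2,5,5,8a-tetramethyl-4a,5,6,7,8,8a-hexahydronaphthalen-1(2H)-ylidene]methyl}-6-methoxybenzene | COc1cc(O[Si](C)(C)C(C)(C)C)cc(/C(Cl)=C2/[C@@H](C)C=C[C@H]3C(C)(C)CCC[C@]23C)c1O[Si](C)(C)C(C)(C)C | intermediate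
22 | 1,4-bis(tert-butyldimethylsilyloxy)-2-{(E)-chloro[(2S,4aS,8aS)-2,5,5,8a-tetramethyloctahydronaphthalen-1(2H)-ylidene]methyl}-6-methoxybenzene | COc1cc(O[Si](C)(C)C(C)(C)C)cc(/C(Cl)=C2/[C@@H](C)CC[C@H]3C(C)(C)CCC[C@]23C)c1O[Si](C)(C)C(C)(C)C | intermediate
23 | 2-{(E)-chloro[(2S,4aS,8aS)-2,5,5,8a-tetramethyloctahydronaphthalen-1(2H)-ylidene]methyl}-6-methoxybenzene-1,4-diol | COc1cc(O)cc(/C(Cl)=C2/[C@@H](C)CC[C@H]3C(C)(C)CCC[C@]23C)c1O | target

**Totals**

Total step count: 15. Longest linear sequence: 12 steps (1, 2, 4, 5, 6, 7, 8, 11, 12, 13, 14, 15).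

**Steps most likely to fail**

1. Step 13 (Proposed new method). The unactivated cycloaddition may be slower than ionisation, HCl loss or dimerisation of the chloroallene; a stepwise diradical course may erode the transfer from axis to centres; and cis ring fusion may compete with trans. The fallback uses known chemistry, sets out from 8 and returns at 21. Ester 8 is saponified (LiOH) to (2E,8E,10E)-3,7,7-trimethyldodeca-2,8,10-trienoic acid F1. F1 is coupled (DCC, DMAP) with (S)-4-benzyloxazolidin-2-one to the N-acyl oxazolidinone F2. Me2AlCl in CH2Cl2 at −30 °C then promotes the auxiliary-controlled intramolecular Diels–Alder reaction of the chelated imide (endo, diene anti to benzyl), which should give the trans-fused octalin imide F3 with the C8 methyl, the C9 acyl group and the C10 methyl all cis. Me3Al/MeONHMe·HCl converts F3 into the N-methoxy-N-methylamide F4. The aryl Grignard reagent [2,5-bis(tert-butyldimethylsilyloxy)-3-methoxyphenyl]magnesium chloride F5 (from 17 with i-PrMgCl·LiCl) adds to F4 to give the aryl ketone F6. (PhO)3P/Cl2 with Et3N converts the ketone into the chloroalkene, and the (E) isomer, which is 21, is separated from its geometric isomer.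

2. Step 12. The axis may lose purity through a propargyl/allenyl ion pair, chloride may return at the tertiary carbon to give the propargylic chloride, and the chlorosulfite may eliminate to the enyne. The fallback reaches 20 by anti 1,3-substitution instead; it sets out from 9 and returns at 20. Sharpless epoxidation of 9 with L-(+)-diethyl tartrate gives [(2S,3S)-3-methyl-3-[(5E,7E)-4,4-dimethylnona-5,7-dien-1-yl]oxiran-2-yl]methanol F7. The Appel reaction gives the (2R,3S)-chloromethyl oxirane F8. LiN(i-Pr)2 takes F8 through the (3S)-chlorovinyl carbinol F9 to (3S,8E,10E)-3,7,7-trimethyldodeca-8,10-dien-1-yn-3-ol F10. Sonogashira coupling with 17 gives the (3S)-aryl alkynol F11. MsCl/Et3N at −78 °C gives the methanesulfonate F12, and LiCl/CuCl (LiCuCl2) in THF displaces it by anti SN2′ to give the same (aR) allene 20.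

3. Step 15. The hydroquinone may autoxidise as it is set free, giving quinone and coupled material. The fallback passes through the quinone on purpose; it sets out from 22 and returns at 23. Compound 22 is desilylated with Bu4NF and the crude product is oxidised with Ag2O to 2-{(E)-chloro[(2S,4aS,8aS)-2,5,5,8a-tetramethyloctahydronaphthalen-1(2H)-ylidene]methyl}-6-methoxycyclohexa-2,5-diene-1,4-dione F13. F13 is purified and then reduced with aqueous Na2S2O4 under argon to 23.

**Further compounds**

F1 | step 13 | (2E,8E,10E)-3,7,7-trimethyldodeca-2,8,10-trienoic acid | OC(=O)/C=C(\C)CCCC(C)(C)/C=C/C=C/C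
F2 | step 13 | (4S)-4-benzyl-3-[(2E,8E,10E)-3,7,7-trimethyldodeca-2,8,10-trienoyl]-1,3-oxazolidin-2-one | O=C1OC[C@H](Cc2ccccc2)N1C(=O)/C=C(\C)CCCC(C)(C)/C=C/C=C/C
F3 | step 13 | (4S)-4-benzyl-3-{[(1S,2S,4aS,8aS)-2,5,5,8a-tetramethyl-1,2,4a,5,6,7,8,8a-octahydronaphthalen-1-yl]carbonyl}-1,3-oxazolidin-2-one | O=C1OC[C@H](Cc2ccccc2)N1C(=O)[C@H]3[C@@H](C)C=C[C@H]4C(C)(C)CCC[C@]34C
F4 | step 13 | (1S,2S,4aS,8aS)-N-methoxy-N,2,5,5,8a-pentamethyl-1,2,4a,5,6,7,8,8a-octahydronaphthalene-1-carboxamide | CON(C)C(=O)[C@H]1[C@@H](C)C=C[C@H]2C(C)(C)CCC[C@]12C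
F5 | step 13 | [2,5-bis(tert-butyldimethylsilyloxy)-3-methoxyphenyl]magnesium chloride | Cl[Mg]c1cc(O[Si](C)(C)C(C)(C)C)cc(OC)c1O[Si](C)(C)C(C)(C)C
F6 | step 13 | [2,5-bis(tert-butyldimethylsilyloxy)-3-methoxyphenyl][(1S,2S,4aS,8aS)-2,5,5,8a-tetramethyl-1,2,4a,5,6,7,8,8a-octahydronaphthalen-1-yl]methanone | COc1cc(O[Si](C)(C)C(C)(C)C)cc(C(=O)[C@H]2[C@@H](C)C=C[C@H]3C(C)(C)CCC[C@]23C)c1O[Si](C)(C)C(C)(C)C
F7 | step 12 | [(2S,3S)-3-methyl-3-[(5E,7E)-4,4-dimethylnona-5,7-dien-1-yl]oxiran-2-yl]methanol | OC[C@@H]1O[C@@]1(C)CCCC(C)(C)/C=C/C=C/C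
F8 | step 12 | (2R,3S)-2-(chloromethyl)-3-methyl-3-[(5E,7E)-4,4-dimethylnona-5,7-dien-1-yl]oxirane | ClC[C@@H]1O[C@@]1(C)CCCC(C)(C)/C=C/C=C/C
F9 | step 12 | (3S,8E,10E)-1-chloro-3,7,7-trimethyldodeca-1,8,10-trien-3-ol | C/C=C/C=C/C(C)(C)CCC[C@](C)(O)C=CCl
F10 | step 12 | (3S,8E,10E)-3,7,7-trimethyldodeca-8,10-dien-1-yn-3-ol | C/C=C/C=C/C(C)(C)CCC[C@](C)(O)C#C
F11 | step 12 | (3S,8E,10E)-1-[2,5-bis(tert-butyldimethylsilyloxy)-3-methoxyphenyl]-3,7,7-trimethyldodeca-8,10-dien-1-yn-3-ol | C/C=C/C=C/C(C)(C)CCC[C@](C)(O)C#Cc1cc(O[Si](C)(C)C(C)(C)C)cc(OC)c1O[Si](C)(C)C(C)(C)C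
F12 | step 12 | (3S,8E,10E)-1-[2,5-bis(tert-butyldimethylsilyloxy)-3-methoxyphenyl]-3,7,7-trimethyldodeca-8,10-dien-1-yn-3-yl methanesulfonate | C/C=C/C=C/C(C)(C)CCC[C@](C)(OS(C)(=O)=O)C#Cc1cc(O[Si](C)(C)C(C)(C)C)cc(OC)c1O[Si](C)(C)C(C)(C)C
F13 | step 15 | 2-{(E)-chloro[(2S,4aS,8aS)-2,5,5,8a-tetramethyloctahydronaphthalen-1(2H)-ylidene]methyl}-6-methoxycyclohexa-2,5-diene-1,4-dione | COC1=CC(=O)C=C(/C(Cl)=C2/[C@@H](C)CC[C@H]3C(C)(C)CCC[C@]23C)C1=O
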